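**Retrosynthetic overview**
1. The strategy rests on the γ-lactone ring O1–C2(=O)–C3–C4–C5. C5 carries the ring oxygen and the chain (first carbon C1′), so it can start as a boron-bearing carbon. C4 carries CO2H cis to the chain, and C3 carries a methyl trans to CO2H.
2. 25 ⇒ phenyl lactone 24 (phenyl as masked CO2H, RuO4) ⇒ 1,4-diol 21 ⇒ secondary boronate 18 (C5–B to C5–O with retention).
3. 18 ⇒ one three-component conjunctive coupling of chain Grignard 7, (S,E)-alkenylboronate 15 and phenyl triflate 16. It forms C5–C1′ and C4–phenyl by anti addition across the E C4=C5 bond.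
4. 15 ⇒ (R)-Roche ester 10 (C3 from the chiral pool) plus the hindered diol 9 on boron, used instead of pinacol to hold back direct Suzuki transfer. 7 ⇒ 1,12-dibromododecane 2 + ethyl acetoacetate 1.
5. Ring order: the lactone is the only ring and closes late (step 13, O1–C2 bond). The key step closes no ring.

Key step: step 10

Remark: the sense of induction of the ferrocenyl bisphosphine on this substrate is not assigned in advance; both antipodes are commercial, and the one that puts palladium on the C4 Re face is assumed to be picked in a test run. Lactone numbering is used for all intermediates, and "B(mac)" means the cyclic boronate of diol 9.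

**Step 1**
Reactants: 1 ethyl acetoacetate; 2 1,12-dibromododecane
Product: 3 ethyl 2-acetyl-14-bromotetradecanoate (racemic)
Conditions: K2CO3 (1.5 equiv), 2 (3 equiv), DMF, 60 °C
Reagents that add atoms: none
Why: Acetoacetic ester alkylation, in which the stabilised enolate displaces one primary bromide by SN2, the threefold excess of 2 (recovered afterwards) holds back reaction at both ends, and the new stereocentre does not matter because step 2 destroys it.

**Step 2**
Reactants: 3 ethyl 2-acetyl-14-bromotetradecanoate
Product: 5 15-bromopentadecan-2-one, via β-keto acid 4 (not isolated)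
Conditions: 48% aq HBr, AcOH, reflux
Reagents that add atoms: none
Why: Acidic ester hydrolysis followed by thermal decarboxylation of the β-keto acid (ketone cleavage of the acetoacetic ester synthesis), and in hydrobromic acid any substitution at the primary bromide is degenerate, so the C–Br bond is kept.

**Step 3**
Reactants: 5 15-bromopentadecan-2-one
Product: 6 2-(13-bromotridecyl)-2-methyl-1,3-dioxolane
Conditions: ethylene glycol (3 equiv), p-TsOH·H2O (cat.), toluene, Dean–Stark, reflux
Reagents that add atoms: ethylene glycol, OCCO
Why: Acid-catalysed ketalisation with azeotropic removal of water masks the methyl ketone for the organomagnesium and borate stages, and the primary bromide is inert to these conditions.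

**Step 4**
Reactants: 6 2-(13-bromotridecyl)-2-methyl-1,3-dioxolane
Product: 7 [13-(2-methyl-1,3-dioxolan-2-yl)tridecyl]magnesium bromide (THF solution, titrated and used directly)
Conditions: Mg turnings (activated with a trace of 1,2-dibromoethane), THF, 40–50 °C, slow addition
Reagents that add atoms: magnesium, [Mg]
Why: Grignard formation by magnesium insertion into the primary C–Br bond, where the dioxolane tolerates organomagnesium reagents and slow addition at moderate dilution limits Wurtz coupling.

**Step 5**
Reactants: 8 acenaphthenequinone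
Product: 9 cis-1,2-dimethyl-1,2-dihydroacenaphthylene-1,2-diol (meso; 1R,2S; "mac diol")
Conditions: AlMe3 (2.5 equiv), toluene, 0 °C → rt; aq Rochelle salt; recrystallisation
Reagents that add atoms: trimethylaluminium, C[Al](C)C
Why: Twofold 1,2-addition of methyl to the 1,2-diketone, in which the bulky aluminium alkoxide formed first shields its own face, so the second methyl should enter syn to the first and give the cis (meso) diol, the only isomer able to bridge boron, which recrystallisation frees from any trans isomer.

**Step 6**
Reactants: 10 methyl (R)-3-hydroxy-2-methylpropanoate (Roche ester)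
Product: 11 methyl (R)-3-(tert-butyldimethylsilyloxy)-2-methylpropanoate
Conditions: TBSCl, imidazole, CH2Cl2, 0 °C → rt
Reagents that add atoms: tert-butyldimethylsilyl chloride, CC(C)(C)[Si](C)(C)Cl
Why: Imidazole-promoted silylation of the primary alcohol, which leaves untouched the stereocentre that becomes C3 and comes from the chiral pool.

**Step 7**
Reactants: 11 methyl (R)-3-(tert-butyldimethylsilyloxy)-2-methylpropanoate
Product: 12 (R)-3-(tert-butyldimethylsilyloxy)-2-methylpropanal
Conditions: DIBAL-H (1.05 equiv), CH2Cl2, −78 °C; aq Rochelle salt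
Reagents that add atoms: none
Why: Partial ester reduction with DIBAL-H, which at −78 °C stays at the aldehyde oxidation level until the quench, and the α-stereocentre is kept if the crude aldehyde is used at once without chromatography.

**Step 8**
Reactants: 12 (R)-3-(tert-butyldimethylsilyloxy)-2-methylpropanal
Product: 13 (S)-tert-butyl-dimethyl-[(2-methylbut-3-ynyl)oxy]silane
Conditions: dimethyl (1-diazo-2-oxopropyl)phosphonate (1.3 equiv), K2CO3 (2 equiv), MeOH, 0 °C → rt
Reagents that add atoms: Ohira–Bestmann reagent, COP(=O)(OC)C(=[N+]=[N-])C(C)=O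
Why: Seyferth–Gilbert homologation in the Ohira–Bestmann variant turns the aldehyde into the terminal alkyne with one added carbon (the future C5) under base that is mild enough at 0 °C to leave the α-stereocentre intact (the descriptor changes from R to S only through CIP priorities).

**Step 9**
Reactants: 13 (S)-tert-butyl-dimethyl-[(2-methylbut-3-ynyl)oxy]silane; 9 mac diol
Product: 15 (1E,3S)-4-(tert-butyldimethylsilyloxy)-3-methylbut-1-enylboronic acid B(mac) ester, via alkenyl catechol boronate 14 (not isolated)
Conditions: catecholborane (1.1 equiv), neat, 70 °C; then 9 (1.05 equiv), THF, rt; wash with dilute aq NaOH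
Reagents that add atoms: catecholborane, B1Oc2ccccc2O1
Why: Syn hydroboration of the terminal alkyne places boron on the terminal carbon and fixes the E geometry, and the labile catechol ester is then exchanged for the chelating, more electron-rich ditertiary diol 9 (boronate transesterification).

**Step 10**
Reactants: 15 (S,E)-alkenyl B(mac) boronate; 7 chain Grignard reagent; 16 phenyl trifluoromethanesulfonate
Product: 18 tert-butyl-dimethyl-{[(2S,3R,4S)-4-B(mac)-2-methyl-17-(2-methyl-1,3-dioxolan-2-yl)-3-phenylheptadecyl]oxy}silane (lactone numbering: C3 S / C4 R / C5 S), via magnesium ate complex 17 (not isolated)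
Conditions: 15, NaOTf (2 equiv), THF, 0 °C; 7 (1.0 equiv), 0 °C → rt; then 16 (1.1 equiv), Pd(OAc)2 (3 mol %), MandyPhos (3.6 mol %), THF/DMSO, 40–60 °C
Reagents that add atoms: none
Why: Grignard reagent 7 adds to the vacant boron orbital of 15 (NaOTf takes up bromide and drives ate formation), and oxidative addition of 16 to Pd(0)/bisphosphine gives a cationic phenylpalladium species that binds the electron-rich C4=C5 bond of 17. The alkyl group then shifts from boron to C5 antiperiplanar to the developing C4–Pd bond (1,2-metallate rearrangement) and reductive elimination joins phenyl to C4 with retention; the closest known reactions are the enantioselective Pd/MandyPhos conjunctive cross-coupling of β-alkyl-substituted E-alkenyl B(mac) ate complexes with aryl triflates and the same coupling of Grignard-derived ate complexes with NaOTf. No ring is closed. C5 (S) and C4 (R) are tied to each other by the E geometry and the anti mechanism, which after stereoretentive oxidation and lactonisation places chain and aryl cis on the ring. Their absolute sense, and with it the trans C3/C4 relation, follows from the alkene face taken by palladium (C4 Re face): the ligand dictates it, and in the conformer with C3–H eclipsing the alkene this face is flanked by the methyl group and lies opposite CH2OTBS, so the substrate bias should be matched. The step needs metallate shift to win over direct alkenyl transfer (Suzuki coupling) and over β-hydride elimination from C4–Pd, which the hindered diol on boron and the wide-bite-angle ligand should secure.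

**Step 11**
Reactants: 18 secondary B(mac) boronate
Product: 20 (2S,3R,4S)-1-(tert-butyldimethylsilyloxy)-2-methyl-17-(2-methyl-1,3-dioxolan-2-yl)-3-phenylheptadecan-4-ol, via borate ester 19 (not isolated)
Conditions: 30% H2O2, 3 M aq NaOH, THF, 0 °C → rt
Reagents that add atoms: hydrogen peroxide, OO
Why: Alkaline peroxide oxidation of the C–B bond, in which hydroperoxide adds to boron, C5 migrates to oxygen with retention of configuration and the borate ester is then hydrolysed, while silyl ether and ketal are stable to the base.

**Step 12**
Reactants: 20 silyl ether ketal alcohol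
Product: 21 (16S,17R,18S)-16,19-dihydroxy-18-methyl-17-phenylnonadecan-2-one
Conditions: 2 M aq HCl, THF, rt
Reagents that add atoms: water, O
Why: Aqueous acid hydrolyses the primary TBS ether and the dioxolane in one operation, and no stereocentre is at risk because none lies next to a carbonyl group or a leaving group at this stage.

**Step 13**
Reactants: 21 keto diol
Product: 24 (3S,4R,5S)-3-methyl-5-(14-oxopentadecyl)-4-phenyldihydrofuran-2(3H)-one, via hydroxy aldehyde 22 (not isolated), via lactol 23 (not isolated)
Conditions: TEMPO (0.2 equiv), PhI(OAc)2 (2.5 equiv), CH2Cl2, rt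
Reagents that add atoms: none
Why: TEMPO/PhI(OAc)2 oxidative lactonisation, in which the oxoammonium salt oxidises the unhindered primary alcohol first, the C5 hydroxyl closes on the aldehyde (5-exo-trig, O1–C2 bond) faster than C3 can epimerise, and the lactol is oxidised on to the γ-lactone with chain and phenyl cis and methyl trans to phenyl.

**Step 14**
Reactants: 24 phenyl keto lactone
Product: 25 (2S,3S,4S)-4-methyl-5-oxo-2-(14-oxopentadecyl)tetrahydrofuran-3-carboxylic acid (target)
Conditions: RuCl3·xH2O (5 mol %), NaIO4 (18 equiv), EtOAc/MeCN/H2O, rt; acidic work-up without base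
Reagents that add atoms: sodium periodate, [Na+].[O-]I(=O)(=O)=O; water, O
Why: Catalytic RuO4 degradation of the phenyl ring to the carboxylic acid with retention at the former benzylic carbon, where lactone, ketone and saturated chain are far less reactive than the arene and the neutral to acidic medium avoids epimerisation of C4 to the trans acid.

**Compound list**
1 | ethyl acetoacetate | CCOC(=O)CC(C)=O | starting material
2 | 1,12-dibromododecane | BrCCCCCCCCCCCCBr | starting material
3 | ethyl 2-acetyl-14-bromotetradecanoate (racemic) | CCOC(=O)C(CCCCCCCCCCCCBr)C(C)=O | intermediate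
4 | 2-acetyl-14-bromotetradecanoic acid (β-keto acid, not isolated) | OC(=O)C(CCCCCCCCCCCCBr)C(C)=O | intermediate
5 | 15-bromopentadecan-2-one | CC(=O)CCCCCCCCCCCCCBr | intermediate
6 | 2-(13-bromotridecyl)-2-methyl-1,3-dioxolane | CC1(CCCCCCCCCCCCCBr)OCCO1 | intermediate
7 | [13-(2-methyl-1,3-dioxolan-2-yl)tridecyl]magnesium bromide | CC1(CCCCCCCCCCCCC[Mg]Br)OCCO1 | intermediate
8 | acenaphthenequinone | O=C1C(=O)c2cccc3cccc1c23 | starting material
9 | cis-1,2-dimethyl-1,2-dihydroacenaphthylene-1,2-diol (meso, mac diol) | C[C@@]1(O)[C@](C)(O)c2cccc3cccc1c23 | intermediate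
10 | methyl (R)-3-hydroxy-2-methylpropanoate | COC(=O)[C@H](C)CO | starting material
11 | methyl (R)-3-(tert-butyldimethylsilyloxy)-2-methylpropanoate | COC(=O)[C@H](C)CO[Si](C)(C)C(C)(C)C | intermediate
12 | (R)-3-(tert-butyldimethylsilyloxy)-2-methylpropanal | O=C[C@H](C)CO[Si](C)(C)C(C)(C)C | intermediate
13 | (S)-tert-butyl-dimethyl-[(2-methylbut-3-ynyl)oxy]silane | C#C[C@H](C)CO[Si](C)(C)C(C)(C)C | intermediate
14 | 2-[(1E,3S)-4-(tert-butyldimethylsilyloxy)-3-methylbut-1-enyl]-1,3,2-benzodioxaborole (not isolated) | C[C@H](CO[Si](C)(C)C(C)(C)C)/C=C/B1Oc2ccccc2O1 | intermediate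
15 | (1E,3S)-4-(tert-butyldimethylsilyloxy)-3-methylbut-1-enylboronic acid, cyclic ester with 9 | C[C@H](CO[Si](C)(C)C(C)(C)C)/C=C/B1O[C@]2(C)[C@](C)(O1)c1cccc3cccc2c13 | intermediate
16 | phenyl trifluoromethanesulfonate | O=S(=O)(Oc1ccccc1)C(F)(F)F | starting material
17 | bromomagnesium alkyl(alkenyl) B(mac) ate complex (boron configuration not defined, not isolated) | CC1(CCCCCCCCCCCCC[B-]2(/C=C/[C@H](C)CO[Si](C)(C)C(C)(C)C)O[C@]3(C)[C@](C)(O2)c2cccc4cccc3c24)OCCO1.[Mg+]Br | intermediate
18 | (2S,3R,4S)-secondary B(mac) boronate with C2 methyl, C3 phenyl, C4 boron, C1 OTBS and ketal chain | CC1(CCCCCCCCCCCCC[C@H](B2O[C@]3(C)[C@](C)(O2)c2cccc4cccc3c24)[C@@H](c2ccccc2)[C@H](C)CO[Si](C)(C)C(C)(C)C)OCCO1 | intermediate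
19 | borate ester from C5-to-oxygen migration (not isolated) | CC1(CCCCCCCCCCCCC[C@H](OB2O[C@]3(C)[C@](C)(O2)c2cccc4cccc3c24)[C@@H](c2ccccc2)[C@H](C)CO[Si](C)(C)C(C)(C)C)OCCO1 | intermediate
20 | (2S,3R,4S)-1-(tert-butyldimethylsilyloxy)-2-methyl-17-(2-methyl-1,3-dioxolan-2-yl)-3-phenylheptadecan-4-ol | CC1(CCCCCCCCCCCCC[C@H](O)[C@@H](c2ccccc2)[C@H](C)CO[Si](C)(C)C(C)(C)C)OCCO1 | intermediate
21 | (16S,17R,18S)-16,19-dihydroxy-18-methyl-17-phenylnonadecan-2-one | CC(=O)CCCCCCCCCCCCC[C@H](O)[C@@H](c1ccccc1)[C@H](C)CO | intermediate
22 | (2S,3R,4S)-4-hydroxy-2-methyl-18-oxo-3-phenylnonadecanal (not isolated) | CC(=O)CCCCCCCCCCCCC[C@H](O)[C@@H](c1ccccc1)[C@H](C)C=O | intermediate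
23 | lactol of 22 (anomeric centre undefined, not isolated) | CC(=O)CCCCCCCCCCCCC[C@@H]1OC(O)[C@@H](C)[C@@H]1c2ccccc2 | intermediate
24 | (3S,4R,5S)-3-methyl-5-(14-oxopentadecyl)-4-phenyldihydrofuran-2(3H)-one | CC(=O)CCCCCCCCCCCCC[C@@H]1OC(=O)[C@@H](C)[C@@H]1c2ccccc2 | intermediate
25 | (2S,3S,4S)-4-methyl-5-oxo-2-(14-oxopentadecyl)tetrahydrofuran-3-carboxylic acid | CC(=O)CCCCCCCCCCCCC[C@@H]1OC(=O)[C@@H](C)[C@@H]1C(=O)O | target

**Step count**
Total: 14 steps. Longest linear sequence: 9 steps, from 10 through steps 6–14. The chain branch from 1 and 2 through steps 1–4 and 10–14 is equally long.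

**Steps most likely to fail**

**Step 10.** Several processes may go wrong here.
- Ate formation at the hindered boron may stay incomplete.
- The branched C3 substituent may slow alkene binding, so that direct alkenyl transfer to palladium or β-hydride elimination takes over.
- Facial selectivity may erode if ligand and substrate turn out mismatched.

The fallback forms the C4–C5 bond by allylboration and uses a vinyl group as the carboxyl surrogate. It sets out from 13 and 7 and comes back at 25. Hydroboration of 13 with pinacolborane (Cy2BH cat.) should give the (S,E)-alkenyl pinacol boronate F1. Matteson homologation with chloromethyllithium (BrCH2Cl, n-BuLi, −78 °C) should then give the (S,E)-allyl pinacol boronate F2. Formylation of 7 with DMF should give the chain aldehyde F3. Allylboration of F3 with F2 under chiral phosphoric acid catalysis (TRIP, antipode chosen for the aldehyde face that leads to 5S) runs through a chair Zimmerman–Traxler transition state. There the E geometry gives the anti relation of C5–OH and the C3 branch, which is the C4/C5 relation of 20, and the product is the anti homoallylic alcohol F4. Aqueous HCl should give the vinyl keto diol F5, and TEMPO/PhI(OAc)2 the vinyl lactone F6. RuCl3/NaIO4 cleavage of the vinyl group then gives 25.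

**Step 14.** Ring degradation may be slow, with competing C–H oxidation along the chain or at C4 and stalling of the ruthenium catalyst. The fallback changes the carboxyl surrogate to an electron-rich arene. It sets out from 15 and 7 and comes back at 25. The coupling of step 10 is run with 4-methoxyphenyl triflate in place of 16 and should give the anisyl B(mac) boronate F7. The operations of steps 11–13 should lead on to the anisyl alcohol F8, the anisyl keto diol F9 and the anisyl lactone F10. Catalytic RuO4 attacks the anisyl ring much more readily than phenyl, and ozonolysis with oxidative work-up becomes an option as well. Less oxidant and a shorter contact time should therefore be enough to reach 25.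

**Step 9.** Exchange of catechol for the hindered ditertiary diol may be sluggish, with hydrolysis or protodeboronation of the sensitive alkenyl catechol boronate during prolonged exchange and work-up. The fallback places boron on the chain and makes the alkene the nucleophile. It sets out from 13, 7 and 9 and comes back at 18.
- Alkene partner: hydrozirconation of 13 with Cp2Zr(H)Cl followed by iodine should give the (S,E)-alkenyl iodide F11. Iodine–lithium exchange (t-BuLi, 2 equiv, Et2O, −78 °C) should give the (S,E)-alkenyllithium F12 with retention of geometry.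
- Boron partner: quenching 7 with trimethyl borate and work-up with aq NH4Cl should give the chain boronic acid F13. This robust alkylboronic acid can be condensed with 9 under forcing azeotropic conditions to the chain B(mac) boronate F14.
- Union: addition of F12 to F14 should give the lithium ate complex F15, which holds the same anion as 17. It is coupled with 16 under the catalyst of step 10, with NaOTf present to take up iodide, to give 18.

**Further compounds**
F1 | step 10 | (S,E)-alkenyl pinacol boronate [2-((1E,3S)-4-TBSO-3-methylbut-1-enyl)-4,4,5,5-tetramethyl-1,3,2-dioxaborolane] | CC1(C)OB(/C=C/[C@H](C)CO[Si](C)(C)C(C)(C)C)OC1(C)C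
F2 | step 10 | (S,E)-allyl pinacol boronate [2-((2E,4S)-5-TBSO-4-methylpent-2-enyl)-4,4,5,5-tetramethyl-1,3,2-dioxaborolane] | CC1(C)OB(C/C=C/[C@H](C)CO[Si](C)(C)C(C)(C)C)OC1(C)C
F3 | step 10 | chain aldehyde [14-(2-methyl-1,3-dioxolan-2-yl)tetradecanal] | CC1(CCCCCCCCCCCCCC=O)OCCO1
F4 | step 10 | anti homoallylic alcohol [(2S,3S,4S)-1-TBSO-3-ethenyl-2-methyl-17-(2-methyl-1,3-dioxolan-2-yl)heptadecan-4-ol] | CC1(CCCCCCCCCCCCC[C@H](O)[C@@H](C=C)[C@H](C)CO[Si](C)(C)C(C)(C)C)OCCO1
F5 | step 10 | vinyl keto diol [(16S,17S,18S)-17-ethenyl-16,19-dihydroxy-18-methylnonadecan-2-one] | CC(=O)CCCCCCCCCCCCC[C@H](O)[C@@H](C=C)[C@H](C)CO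
F6 | step 10 | vinyl lactone [(3S,4S,5S)-4-ethenyl-3-methyl-5-(14-oxopentadecyl)dihydrofuran-2(3H)-one] | CC(=O)CCCCCCCCCCCCC[C@@H]1OC(=O)[C@@H](C)[C@@H]1C=C
F7 | step 14 | anisyl B(mac) boronate [analogue of 18 with 4-methoxyphenyl at C4] | CC1(CCCCCCCCCCCCC[C@H](B2O[C@]3(C)[C@](C)(O2)c2cccc4cccc3c24)[C@@H](c2ccc(OC)cc2)[C@H](C)CO[Si](C)(C)C(C)(C)C)OCCO1
F8 | step 14 | anisyl alcohol [analogue of 20 with 4-methoxyphenyl at C4] | CC1(CCCCCCCCCCCCC[C@H](O)[C@@H](c2ccc(OC)cc2)[C@H](C)CO[Si](C)(C)C(C)(C)C)OCCO1
F9 | step 14 | anisyl keto diol [(16S,17R,18S)-16,19-dihydroxy-17-(4-methoxyphenyl)-18-methylnonadecan-2-one] | CC(=O)CCCCCCCCCCCCC[C@H](O)[C@@H](c1ccc(OC)cc1)[C@H](C)CO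
F10 | step 14 | anisyl lactone [(3S,4R,5S)-4-(4-methoxyphenyl)-3-methyl-5-(14-oxopentadecyl)dihydrofuran-2(3H)-one] | CC(=O)CCCCCCCCCCCCC[C@@H]1OC(=O)[C@@H](C)[C@@H]1c2ccc(OC)cc2
F11 | step 9 | (S,E)-alkenyl iodide [tert-butyl-((2S,3E)-4-iodo-2-methylbut-3-enyloxy)dimethylsilane] | C[C@H](CO[Si](C)(C)C(C)(C)C)/C=C/I
F12 | step 9 | (S,E)-alkenyllithium [(1E,3S)-4-TBSO-3-methylbut-1-enyllithium] | C[C@H](CO[Si](C)(C)C(C)(C)C)/C=C/[Li]
F13 | step 9 | chain boronic acid [13-(2-methyl-1,3-dioxolan-2-yl)tridecylboronic acid] | CC1(CCCCCCCCCCCCCB(O)O)OCCO1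
F14 | step 9 | chain B(mac) boronate [cyclic ester of F13 with 9] | CC1(CCCCCCCCCCCCCB2O[C@]3(C)[C@](C)(O2)c2cccc4cccc3c24)OCCO1
F15 | step 9 | lithium ate complex [lithium salt of the anion of 17] | CC1(CCCCCCCCCCCCC[B-]2(/C=C/[C@H](C)CO[Si](C)(C)C(C)(C)C)O[C@]3(C)[C@](C)(O2)c2cccc4cccc3c24)OCCO1.[Li+]
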